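## Analysis of the target

- The target is a flavonol: a chromen-4-one in which benzo ring A is fused to pyranone ring C, with the 4-hydroxy-3-methoxyphenyl ring B on C2 and oxygen on C3, C5, C7 and C4'.
- O3 and O7 carry sulfate monoesters, while O5 and O4' are free hydroxyls.
- The molecule has no stereocentre, so the whole problem is one of regiochemistry among four oxygens.
- The sulfate monoesters are strong acids, very polar and acid-labile (the enol-type O3 ester most of all), so they have to be introduced near the end and kept as salts.
- The four hydroxyls differ usefully: 7-OH is the most acidic, 4'-OH is close to it, 3-OH is an enolic hydroxyl, and 5-OH is held in a six-membered hydrogen bond to the C4 carbonyl and is the least reactive.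
- The difficulty is to sulfate exactly O3 and O7, and to build the 5,7-dioxygenated ring A fused to ring C without a long phloroglucinol protection sequence.
- The strategy rests on one feature of ring A: O1 (on C8a) and O5 (on C5) are ortho, and O7 (on C7) is para, to C4a, which carries the C4 carbonyl. All three C–O bonds can therefore be made by displacing fluoride from a 2,4,6-trifluorobenzoyl unit, the first of them intramolecularly to close ring C.

## Retrosynthetic reasoning

**O4'–benzyl.** The target 17 is traced back to its 4'-O-benzyl ether 16. O4' is nearly as reactive as O7 and must be masked during sulfation. A benzyl ether is chosen because it is removed by neutral hydrogenolysis, which leaves sulfate esters alone. An acid-labile mask would put the O3 sulfate at risk.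

**Two O–S bonds.** 16 is cut at both O–S bonds to the triol 15 (3,5,7-trihydroxy, O4' benzylated). The sulfates go on last among the heavy-atom changes, because every later intermediate would be an anionic, water-soluble species. The forward reaction has to distinguish O3 and O7 from O5. The hydrogen bond of 5-OH to the C4 carbonyl provides that distinction, so no extra protecting group is needed.

**Three 4-methoxybenzyl ethers.** 15 comes from the tris(4-methoxybenzyl) ether 14. One acid treatment frees O3, O5 and O7 together, and the slower-ionising plain benzyl ether on O4' stays.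

**C5–O and C7–O.** 14 is cut at both ring A ether bonds to the 5,7-difluorochromone 12 and the potassium alkoxide 13 (made from alcohol 1 with KH). C5 is ortho and C7 is para to the C4 carbonyl, so both fluorides are activated for addition–elimination. The potassium salt is chosen for this step because its looser ion pair is the better nucleophile for the sluggish second displacement. The same alcohol is used for O3, O5 and O7, so the order of displacement does not matter and one deprotection serves all three.

**C2–C3 and O1–C8a (key disconnection).** 12 is opened at O1–C8a to the 2-alkoxy-1,3-diketone 11, and 11 is cut at C2–C3 to the enolate 10 of ketone 7 and the ring B acid chloride 9. This is the place to cut because it joins the two halves of the flavonol at the right oxidation level and uses one of three equivalent fluorines as the ring-closing leaving group. No protected phloroglucinol and no later oxidation are needed. The forward reaction must acylate the enolate on carbon and then close a six-membered ring by intramolecular fluoride displacement.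

**C4–C4a.** Ketone 7 is cut between the carbonyl carbon and the arene to the aryllithium 6 (from 1,3,5-trifluorobenzene 5) and the N-methoxy-N-methyl amide 4. The C–H of 5 lies between two fluorines and is easily lithiated, and the amide stops the addition at the ketone stage.

**Side-chain ether and acid chloride.** Amide 4 is cut at its CH2–O bond to the sodium alkoxide 3 (from 1 with NaH) and the chloroacetamide 2. Acid chloride 9 comes from the commercial acid 8, which already carries the benzyl ether on O4'.

## Alternatives that were turned down

**Alternative 1: aryne insertion.**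
- Disconnection: C4–C4a, O1–C8a and O1–C2. Ring A would come from the aryne precursor 3,5-bis(methoxymethoxy)-2-(trimethylsilyl)phenyl trifluoromethanesulfonate A2, and the C2–C3–C4 unit with ring B from (Z)-3-(4-benzyloxy-3-methoxyphenyl)-2-(methoxymethoxy)acrylic acid A3.
- Forward key step: fluoride would release the aryne, the carboxylate would add at the future C8a, the aryl anion would take the acyl carbon, and the freed phenoxide would add to C2. The product would be racemic trans-2-(4-benzyloxy-3-methoxyphenyl)-3,5,7-tris(methoxymethoxy)chroman-4-one A1.
- For: all ring A oxygens are in place from the start and the conditions are mild. On that point it is stronger than the chosen route, which needs a separate fluoride displacement step.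
- Against: A1 is two hydrogens too rich, and its two stereocentres would be made only to be removed by an extra dehydrogenation. The conjugate addition is reversible. Protonation of the aryl anion (simple O-arylation of the acid) competes with acyl transfer. A2 needs several steps in which a symmetric triphenol has to be desymmetrised. After acetal removal the same triol 15 would be reached.
- Comparison: the chosen strategy reaches the flavonol oxidation level directly from a commercial arene in fewer operations.

**Alternative 2: thermal condensation.**
- Disconnection: C4–C4a and O1–C2, between phloroglucinol A6 and ethyl 2-(benzoyloxy)-3-(4-benzyloxy-3-methoxyphenyl)-3-oxopropanoate A5.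
- Forward key step: heating the two without solvent would give 2-(4-benzyloxy-3-methoxyphenyl)-5,7-dihydroxy-4-oxo-4H-chromen-3-yl benzoate A4.
- For: it is the shortest possible assembly and needs no ring A protection. Hydrolysis of the benzoate in A4 would give 15 at once, so on step count it beats the chosen route.
- Against: the melt needs temperatures at which the benzyl ether and the acyloxy keto ester are at risk (acyl transfer to the free hydroxyls of A6, decarboxylative breakdown). The two partners can also condense in the opposite, Pechmann-type sense, and nothing in the substrates controls which mode wins.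
- Comparison: the chosen strategy forms each bond under mild conditions with the regiochemistry fixed by structure.

**Alternative 3: ring A benzannulation.**
- Disconnection: all of ring A (C8–C8a, C7–C8, C5–C6, C4a–C5), from the pyranonyl diazo ketone 2-diazo-1-[6-(4-benzyloxy-3-methoxyphenyl)-5-(methoxymethoxy)-4-oxo-4H-pyran-2-yl]ethanone A8 and tert-butoxyacetylene A9.
- Forward key step: irradiation would cause Wolff rearrangement to a ketene, [2+2] addition to A9, ring opening and 6π closure. The product would be 2-(4-benzyloxy-3-methoxyphenyl)-7-tert-butoxy-5-hydroxy-3-(methoxymethoxy)chromen-4-one A7.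
- For: four bonds form in one operation, and O5 and O7 come out differentiated (free phenol against tert-butyl ether). The chosen route never achieves that by protecting groups, so on that point this alternative is stronger.
- Against: A8 needs O-protection, C-arylation of a pyranone and a diazo ketone synthesis. 4-Pyranones are themselves photolabile at the wavelengths that drive the Wolff step. A9 is volatile and thermally fragile. The pyranone C=C bond has to serve as the vinyl terminus of the electrocyclisation.
- Comparison: for this target the O5/O7 distinction is already supplied by the hydrogen bond at O5, so the extra length buys little. The chosen strategy takes ring A with the right substitution pattern from a commercial arene.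

Key step: step 4

Assumption: aryl hydrogen sulfates hydrolyse in their free acid form, so 16 and 17 are made and handled as salts (triethylammonium, then sodium); names and SMILES show the neutral acids, and 17 as drawn is the protonated form of the isolated disodium salt.

## Route

Step 1
Reactants: 1 4-methoxybenzyl alcohol; 2 2-chloro-N-methoxy-N-methylacetamide
Product: 4 N-methoxy-N-methyl-2-(4-methoxybenzyloxy)acetamide, via sodium 4-methoxybenzyl oxide 3 (not isolated)
Conditions: NaH (1.05 equiv), 1 (1.1 equiv), THF, 0 °C; then 2, Bu4NI (cat.), 0 °C → rt
Reagents that add atoms: none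
Why: Williamson ether synthesis: alkoxide 3 displaces chloride by SN2 at a carbon activated by the adjacent carbonyl. The N-methoxy-N-methyl amide is a poor acyl donor toward alkoxides at this temperature.

Step 2
Reactants: 5 1,3,5-trifluorobenzene; 4 N-methoxy-N-methyl-2-(4-methoxybenzyloxy)acetamide
Product: 7 2-(4-methoxybenzyloxy)-1-(2,4,6-trifluorophenyl)ethanone, via 2,4,6-trifluorophenyllithium 6 (not isolated)
Conditions: n-BuLi, THF, −78 °C; then 4, −78 → −60 °C; aq. NH4Cl (cold quench)
Reagents that add atoms: none
Why: Lithiation of a C–H flanked by two fluorines gives 6, which is kept cold so that it does not lose LiF to an aryne. Weinreb ketone synthesis: the chelated tetrahedral adduct persists until the quench, so addition stops at the ketone.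

Step 3
Reactants: 8 4-benzyloxy-3-methoxybenzoic acid
Product: 9 4-benzyloxy-3-methoxybenzoyl chloride
Conditions: (COCl)2, DMF (cat.), CH2Cl2, 0 °C → rt; evaporate, use crude
Reagents that add atoms: oxalyl chloride, O=C(Cl)C(=O)Cl
Why: Acid chloride formation through the catalytic chloroiminium species from DMF. The aryl benzyl ether and methyl ether tolerate the conditions.

Step 4
Reactants: 7 2-(4-methoxybenzyloxy)-1-(2,4,6-trifluorophenyl)ethanone; 9 4-benzyloxy-3-methoxybenzoyl chloride
Product: 12 2-(4-benzyloxy-3-methoxyphenyl)-5,7-difluoro-3-(4-methoxybenzyloxy)chromen-4-one, via lithium enolate 10 (not isolated), via 2-alkoxy-1,3-diketone 11 (not isolated)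
Conditions: LiN(SiMe3)2 (2.1 equiv), THF, −78 °C; 9 in THF, −78 → 0 °C; then K2CO3, DMF, 60 °C
Reagents that add atoms: none
Why: The first equivalent of LiN(SiMe3)2 deprotonates the only α-carbon of 7 to the chelated (Z)-enolate 10, which attacks the acid chloride on carbon to form C2–C3 (Claisen-type enolate aroylation). The second equivalent deprotonates the more acidic diketone 11 as it forms, which makes the C-acylation irreversible; any enol ester from O-acylation is itself an acyl donor toward remaining enolate and is funnelled the same way. The enolate oxygen on the ring B side of 11 then attacks an ortho C–F carbon of the trifluorophenyl ring, a Meisenheimer adduct stabilised by the C4 carbonyl forms, and loss of fluoride makes O1–C8a. K2CO3 in DMF is not consumed in the net equation; it exchanges lithium for potassium and so frees the oxygen from the tight lithium chelate. Ring C closes in a 6-exo-trig addition–elimination. The closest known reaction type is the one-pot flavone synthesis from ortho-fluoroaryl ketone enolates and aroyl chlorides by acylation and intramolecular SNAr. No stereocentre is created, since the transiently stereogenic C3 of 11 becomes sp2. The step needs carbon over oxygen acylation, which the lithium enolate with excess base at low temperature secures, and it needs no site selectivity in the closure because the two ortho fluorines are equivalent; the fluorides at C5 and C7 survive because no external nucleophile is present.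

Step 5
Reactants: 12 2-(4-benzyloxy-3-methoxyphenyl)-5,7-difluoro-3-(4-methoxybenzyloxy)chromen-4-one; 1 4-methoxybenzyl alcohol
Product: 14 2-(4-benzyloxy-3-methoxyphenyl)-3,5,7-tris(4-methoxybenzyloxy)chromen-4-one, via potassium 4-methoxybenzyl oxide 13 (not isolated)
Conditions: 1 (3.0 equiv), KH (2.6 equiv), THF, 0 °C → rt; then 12, DMPU, rt → 60 °C
Reagents that add atoms: none
Why: Twofold SNAr: C7–F is para and C5–F ortho to the C4 carbonyl, so both Meisenheimer adducts place charge on the carbonyl oxygen, and fluoride is the best leaving group for this mechanism. The first ether slows the second displacement, hence the loosely ion-paired potassium alkoxide 13 in excess with DMPU and warming; whichever fluoride leaves first, the product is the same. The excess alcohol consumes all KH before 12 is added.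

Step 6
Reactants: 14 2-(4-benzyloxy-3-methoxyphenyl)-3,5,7-tris(4-methoxybenzyloxy)chromen-4-one
Product: 15 2-(4-benzyloxy-3-methoxyphenyl)-3,5,7-trihydroxychromen-4-one
Conditions: CF3CO2H (10% v/v), C6HMe5 (6 equiv), CH2Cl2, 0 °C → rt
Reagents that add atoms: none
Why: SN1 acidolysis of the three 4-methoxybenzyl ethers; pentamethylbenzene traps the 4-methoxybenzyl cation by Friedel–Crafts alkylation before it can attack C6 or C8 of ring A. The plain benzyl ether on O4' ionises far more slowly and should survive dilute acid at this temperature.

Step 7
Reactants: 15 2-(4-benzyloxy-3-methoxyphenyl)-3,5,7-trihydroxychromen-4-one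
Product: 16 2-(4-benzyloxy-3-methoxyphenyl)-5-hydroxy-4-oxo-4H-chromene-3,7-diyl bis(hydrogen sulfate), as bis(triethylammonium) salt
Conditions: SO3·NEt3 (6 equiv), NEt3, DMF, 0 → 40 °C; MeOH quench; Sephadex LH-20
Reagents that add atoms: sulfur trioxide–triethylamine complex, CC[N+](CC)(CC)S(=O)(=O)[O-]
Why: O-sulfation of phenols by a sulfur trioxide–amine complex: the acidic 7-OH and the enolic 3-OH react. The 5-OH, tied up in its hydrogen bond to the C4 carbonyl, is the least nucleophilic hydroxyl and should stay free under non-forcing conditions, and O4' is blocked.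

Step 8
Reactants: 16 2-(4-benzyloxy-3-methoxyphenyl)-5-hydroxy-4-oxo-4H-chromene-3,7-diyl bis(hydrogen sulfate)
Product: 17 isorhamnetin 3,7-di-O-sulfate (target), isolated as disodium salt
Conditions: H2 (1 atm), 10% Pd/C, MeOH–H2O, NEt3 (trace), rt; Dowex 50W (Na+ form); lyophilise
Reagents that add atoms: none
Why: Catalytic hydrogenolysis of the benzyl aryl ether; aryl sulfate anions are inert to H2 over palladium, and the neutral to slightly basic medium prevents sulfate hydrolysis. The tetrasubstituted, conjugated C2=C3 bond should not be reduced at atmospheric pressure.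

## Compound list

1 | 4-methoxybenzyl alcohol | COc1ccc(CO)cc1 | starting material
2 | 2-chloro-N-methoxy-N-methylacetamide | CON(C)C(=O)CCl | starting material
3 | sodium 4-methoxybenzyl oxide | COc1ccc(C[O-])cc1.[Na+] | intermediate (not isolated)
4 | N-methoxy-N-methyl-2-(4-methoxybenzyloxy)acetamide | COc1ccc(COCC(=O)N(C)OC)cc1 | intermediate
5 | 1,3,5-trifluorobenzene | Fc1cc(F)cc(F)c1 | starting material
6 | 2,4,6-trifluorophenyllithium | [Li]c1c(F)cc(F)cc1F | intermediate (not isolated)
7 | 2-(4-methoxybenzyloxy)-1-(2,4,6-trifluorophenyl)ethanone | COc1ccc(COCC(=O)c2c(F)cc(F)cc2F)cc1 | intermediate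
8 | 4-benzyloxy-3-methoxybenzoic acid | COc1cc(C(=O)O)ccc1OCc1ccccc1 | starting material
9 | 4-benzyloxy-3-methoxybenzoyl chloride | COc1cc(C(=O)Cl)ccc1OCc1ccccc1 | intermediate
10 | lithium (Z)-2-(4-methoxybenzyloxy)-1-(2,4,6-trifluorophenyl)ethen-1-olate | [Li]O/C(=C\OCc1ccc(OC)cc1)c1c(F)cc(F)cc1F | intermediate (not isolated)
11 | 1-(4-benzyloxy-3-methoxyphenyl)-2-(4-methoxybenzyloxy)-3-(2,4,6-trifluorophenyl)propane-1,3-dione (racemic, enolisable; present as its lithium enolate) | COc1ccc(COC(C(=O)c2ccc(OCc3ccccc3)c(OC)c2)C(=O)c2c(F)cc(F)cc2F)cc1 | intermediate (not isolated)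
12 | 2-(4-benzyloxy-3-methoxyphenyl)-5,7-difluoro-3-(4-methoxybenzyloxy)chromen-4-one | COc1ccc(COc2c(-c3ccc(OCc4ccccc4)c(OC)c3)oc3cc(F)cc(F)c3c2=O)cc1 | intermediate
13 | potassium 4-methoxybenzyl oxide | COc1ccc(C[O-])cc1.[K+] | intermediate (not isolated)
14 | 2-(4-benzyloxy-3-methoxyphenyl)-3,5,7-tris(4-methoxybenzyloxy)chromen-4-one | COc1ccc(COc2cc(OCc3ccc(OC)cc3)c3c(=O)c(OCc4ccc(OC)cc4)c(-c4ccc(OCc5ccccc5)c(OC)c4)oc3c2)cc1 | intermediate
15 | 2-(4-benzyloxy-3-methoxyphenyl)-3,5,7-trihydroxychromen-4-one | COc1cc(-c2oc3cc(O)cc(O)c3c(=O)c2O)ccc1OCc1ccccc1 | intermediate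
16 | 2-(4-benzyloxy-3-methoxyphenyl)-5-hydroxy-4-oxo-4H-chromene-3,7-diyl bis(hydrogen sulfate) (handled as bis(triethylammonium) salt) | COc1cc(-c2oc3cc(OS(=O)(=O)O)cc(O)c3c(=O)c2OS(=O)(=O)O)ccc1OCc1ccccc1 | intermediate
17 | isorhamnetin 3,7-di-O-sulfate (isolated as disodium salt) | COc1cc(-c2oc3cc(OS(=O)(=O)O)cc(O)c3c(=O)c2OS(=O)(=O)O)ccc1O | target

## Step count and least certain steps

Total: 8 steps. Longest linear sequence: 7 steps (1, 2, 4, 5, 6, 7, 8); step 3 is the convergent branch.

**Step 4 (key step).** The most likely failure is acylation of enolate 10 on oxygen, or retro-Claisen cleavage of the 2-alkoxy-1,3-diketone during the warm carbonate stage, both of which would drain material before ring closure. The fallback sets out from 7 and changes the C–C bond formation to an aldol addition, where only carbon attack is possible. Enolate 10 would be added at −78 °C to commercial 4-benzyloxy-3-methoxybenzaldehyde and quenched cold to give 3-(4-benzyloxy-3-methoxyphenyl)-3-hydroxy-2-(4-methoxybenzyloxy)-1-(2,4,6-trifluorophenyl)propan-1-one F1 as a diastereomer mixture. Oxidation with Dess–Martin periodinane would give diketone 11, and K2CO3 in DMF would close it. The fallback comes back to the route at 12.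

**Step 5.** The second displacement may stall, because the first ether deactivates the remaining C–F bond, and reversible alkoxide addition at C2 may open ring C on prolonged heating. The fallback sets out from 12. One equivalent of alkoxide 13 at 0 °C in DMPU-rich solvent should stop after the less hindered para position has reacted, at 2-(4-benzyloxy-3-methoxyphenyl)-5-fluoro-3,7-bis(4-methoxybenzyloxy)chromen-4-one F2. The remaining fluoride would then be replaced by hydroxyl with an α-effect nucleophile (acetohydroxamic acid, K2CO3, DMSO, 80 °C; SNAr followed by Lossen-type fragmentation) to give 2-(4-benzyloxy-3-methoxyphenyl)-5-hydroxy-3,7-bis(4-methoxybenzyloxy)chromen-4-one F3. Acidolysis as in step 6 comes back to the route at 15.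

**Step 6.** The 4-methoxybenzyl cation may alkylate C6 or C8 of the electron-rich ring A faster than the scavenger traps it, and the O4' benzyl ether may be partly lost. The fallback sets out from 12 and avoids carbocations altogether. Sodium allyl oxide F4 (from allyl alcohol and NaH in THF–DMPU) would displace both fluorides to give 5,7-bis(allyloxy)-2-(4-benzyloxy-3-methoxyphenyl)-3-(4-methoxybenzyloxy)chromen-4-one F5. Oxidative cleavage of the single 4-methoxybenzyl ether with DDQ in wet CH2Cl2, with no free phenol present, would give 5,7-bis(allyloxy)-2-(4-benzyloxy-3-methoxyphenyl)-3-hydroxychromen-4-one F6. Deallylation with Pd(PPh3)4 (zerovalent palladium) and morpholine comes back to the route at 15.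

**Step 7.** Sulfation may stop short at the hindered, weakly hydrogen-bonded O3 or run on to O5, and the resulting anionic mixtures are hard to separate. The fallback sets out from 15 and uses a protected sulfate. 2,2,2-Trichloroethyl chlorosulfate with NEt3 and DMAP in THF would give the neutral diester 2-(4-benzyloxy-3-methoxyphenyl)-5-hydroxy-4-oxo-4H-chromene-3,7-diyl bis(2,2,2-trichloroethyl) bis(sulfate) F7, which can be purified on silica. Reductive removal of the trichloroethyl groups with Zn and HCO2NH4 in MeOH comes back to the route at 16.

## Further compounds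

F1 | step 4 | 3-(4-benzyloxy-3-methoxyphenyl)-3-hydroxy-2-(4-methoxybenzyloxy)-1-(2,4,6-trifluorophenyl)propan-1-one (racemic diastereomer mixture) | COc1ccc(COC(C(O)c2ccc(OCc3ccccc3)c(OC)c2)C(=O)c2c(F)cc(F)cc2F)cc1
F2 | step 5 | 2-(4-benzyloxy-3-methoxyphenyl)-5-fluoro-3,7-bis(4-methoxybenzyloxy)chromen-4-one | COc1ccc(COc2cc(F)c3c(=O)c(OCc4ccc(OC)cc4)c(-c4ccc(OCc5ccccc5)c(OC)c4)oc3c2)cc1
F3 | step 5 | 2-(4-benzyloxy-3-methoxyphenyl)-5-hydroxy-3,7-bis(4-methoxybenzyloxy)chromen-4-one | COc1ccc(COc2cc(O)c3c(=O)c(OCc4ccc(OC)cc4)c(-c4ccc(OCc5ccccc5)c(OC)c4)oc3c2)cc1
F4 | step 6 | sodium allyl oxide | C=CC[O-].[Na+]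
F5 | step 6 | 5,7-bis(allyloxy)-2-(4-benzyloxy-3-methoxyphenyl)-3-(4-methoxybenzyloxy)chromen-4-one | C=CCOc1cc(OCC=C)c2c(=O)c(OCc3ccc(OC)cc3)c(-c3ccc(OCc4ccccc4)c(OC)c3)oc2c1
F6 | step 6 | 5,7-bis(allyloxy)-2-(4-benzyloxy-3-methoxyphenyl)-3-hydroxychromen-4-one | C=CCOc1cc(OCC=C)c2c(=O)c(O)c(-c3ccc(OCc4ccccc4)c(OC)c3)oc2c1
F7 | step 7 | 2-(4-benzyloxy-3-methoxyphenyl)-5-hydroxy-4-oxo-4H-chromene-3,7-diyl bis(2,2,2-trichloroethyl) bis(sulfate) | COc1cc(-c2oc3cc(OS(=O)(=O)OCC(Cl)(Cl)Cl)cc(O)c3c(=O)c2OS(=O)(=O)OCC(Cl)(Cl)Cl)ccc1OCc1ccccc1
A1 | alternative 1 | racemic trans-2-(4-benzyloxy-3-methoxyphenyl)-3,5,7-tris(methoxymethoxy)chroman-4-one (one enantiomer drawn) | COc1cc([C@@H]2[C@@H](OCOC)C(=O)c3c(OCOC)cc(OCOC)cc3O2)ccc1OCc1ccccc1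
A2 | alternative 1 | 3,5-bis(methoxymethoxy)-2-(trimethylsilyl)phenyl trifluoromethanesulfonate | COCOc1cc(OCOC)c([Si](C)(C)C)c(OS(=O)(=O)C(F)(F)F)c1
A3 | alternative 1 | (Z)-3-(4-benzyloxy-3-methoxyphenyl)-2-(methoxymethoxy)acrylic acid | COCO/C(=C\c1ccc(OCc2ccccc2)c(OC)c1)C(=O)O
A4 | alternative 2 | 2-(4-benzyloxy-3-methoxyphenyl)-5,7-dihydroxy-4-oxo-4H-chromen-3-yl benzoate | COc1cc(-c2oc3cc(O)cc(O)c3c(=O)c2OC(=O)c2ccccc2)ccc1OCc1ccccc1
A5 | alternative 2 | ethyl 2-(benzoyloxy)-3-(4-benzyloxy-3-methoxyphenyl)-3-oxopropanoate (racemic) | CCOC(=O)C(OC(=O)c1ccccc1)C(=O)c1ccc(OCc2ccccc2)c(OC)c1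
A6 | alternative 2 | phloroglucinol | Oc1cc(O)cc(O)c1
A7 | alternative 3 | 2-(4-benzyloxy-3-methoxyphenyl)-7-tert-butoxy-5-hydroxy-3-(methoxymethoxy)chromen-4-one | COCOc1c(-c2ccc(OCc3ccccc3)c(OC)c2)oc2cc(OC(C)(C)C)cc(O)c2c1=O
A8 | alternative 3 | 2-diazo-1-[6-(4-benzyloxy-3-methoxyphenyl)-5-(methoxymethoxy)-4-oxo-4H-pyran-2-yl]ethanone | COCOc1c(-c2ccc(OCc3ccccc3)c(OC)c2)oc(C(=O)C=[N+]=[N-])cc1=O
A9 | alternative 3 | tert-butoxyacetylene | C#COC(C)(C)C
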